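**Retrosynthetic overview**
1. Punaglandin 3 ⇐ E1cB loss of AcOH across C7–C8 from a 5,6,7‑triacetoxy aldol‑type cyclopentenone; C7 is only a relay stereocentre.
2. Cyclopentenone (the only ring made, formed last) ⇐ Piancatelli rearrangement (4π‑conrotatory electrocyclisation) of a 3‑chloro‑5‑octadienyl‑2‑furylcarbinol; Cl is pre‑installed (furan C3 → C10) and C12 is set by the sugar‑derived C7.
3. Furylcarbinol ⇐ 2‑metallated 4‑chloro‑2‑[(2Z,5Z)‑octadienyl]furan + C1–C8 lactone aldehyde.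
4. Aldehyde ⇐ L‑arabinose (sugar C2, C3, C4 = C5, C6, C7): 3,4‑acetonide, three‑carbon Wittig, hydrogenation, δ‑lactone, oxidation.
5. Chlorofuran ⇐ 3‑bromofuran (Br→Cl, C2 silyl block, C5 alkylation, desilylation) + (2Z,5Z)‑octadienyl bromide (diyne coupling, Lindlar, Appel).

Assumption: prostanoid numbering (C1 = ester carbon, C8–C12 = ring) is used in the comments; the furyl carbinol carbon C8 in 22–24 is an epimeric mixture (no descriptor) because it is ionised in step 13.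

**Step 1**
Reactants: 1 prop‑2‑yn‑1‑ol; 2 1‑bromopent‑2‑yne
Product: 3 octa‑2,5‑diyn‑1‑ol
Conditions: CuI, NaI, K2CO3, DMF, rt
Reagents that add atoms: none
Why: Copper‑acetylide alkylation (Cu‑mediated sp–sp3 coupling) of the terminal alkyne with the propargylic bromide under carbonate base gives the skipped diyne without allene formation.

**Step 2**
Reactants: 3 octa‑2,5‑diyn‑1‑ol
Product: 4 (2Z,5Z)‑octa‑2,5‑dien‑1‑ol
Conditions: H2 (1 atm), Lindlar catalyst, quinoline, EtOAc, rt (stop at 2 equiv H2)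
Reagents that add atoms: none
Why: Lindlar semihydrogenation adds H2 syn to both alkynes, giving the Z,Z skipped diene, with quinoline suppressing over‑reduction.

**Step 3**
Reactants: 4 (2Z,5Z)‑octa‑2,5‑dien‑1‑ol
Product: 5 (2Z,5Z)‑1‑bromoocta‑2,5‑diene
Conditions: CBr4, PPh3, CH2Cl2, 0 °C
Reagents that add atoms: carbon tetrabromide, BrC(Br)(Br)Br
Why: Appel bromination displaces the alkoxyphosphonium at the primary allylic carbon by SN2 at 0 °C, without allylic shift or Z→E isomerisation.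

**Step 4**
Reactants: 6 3‑bromofuran
Product: 8 3‑chlorofuran, via furan‑3‑yllithium 7 (not isolated)
Conditions: n‑BuLi, Et2O, −78 °C; C2Cl6, −78 °C → rt; fractional distillation
Reagents that add atoms: hexachloroethane, ClC(Cl)(Cl)C(Cl)(Cl)Cl
Why: Bromine–lithium exchange at −78 °C gives 3‑furyllithium (regiostable below −40 °C), which is chlorinated by the electrophilic chlorine of hexachloroethane.

**Step 5**
Reactants: 8 3‑chlorofuran; 5 (2Z,5Z)‑1‑bromoocta‑2,5‑diene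
Product: 12 {3‑chloro‑5‑[(2Z,5Z)‑octa‑2,5‑dien‑1‑yl]furan‑2‑yl}trimethylsilane, via (3‑chlorofuran‑2‑yl)lithium 9 (not isolated), via 3‑chloro‑2‑(trimethylsilyl)furan 10 (not isolated), via 5‑lithio‑3‑chloro‑2‑(trimethylsilyl)furan 11 (not isolated)
Conditions: n‑BuLi, THF, −78 °C; TMSCl; n‑BuLi, −78 → −20 °C; 5, DMPU, −78 °C → rt
Reagents that add atoms: chlorotrimethylsilane, C[Si](C)(C)Cl
Why: Sequential directed lithiation: the C2–H flanked by O and Cl is metallated first and blocked with silicon, so the second lithiation occurs at the only remaining α‑position (C5), and that furyllithium is alkylated by SN2 at the primary allylic bromide with the Z alkenes intact.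

**Step 6**
Reactants: 12 {3‑chloro‑5‑[(2Z,5Z)‑octa‑2,5‑dien‑1‑yl]furan‑2‑yl}trimethylsilane
Product: 13 4‑chloro‑2‑[(2Z,5Z)‑octa‑2,5‑dien‑1‑yl]furan
Conditions: TBAF (1 M in wet THF), 0 °C → rt
Reagents that add atoms: none
Why: Fluoride‑induced ipso‑protodesilylation works because the departing furyl anion is stabilised by the ring oxygen and the ortho chlorine, and the alkenes are inert.

**Step 7**
Reactants: 14 L‑arabinose
Product: 15 3,4‑O‑isopropylidene‑β‑L‑arabinopyranose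
Conditions: 2,2‑dimethoxypropane, TsOH (cat.), DMF, rt
Reagents that add atoms: 2,2‑dimethoxypropane, COC(C)(C)OC
Why: Acid‑catalysed transketalisation selects the cis‑3,4‑diol of the pyranose for the five‑membered acetonide and leaves the hemiacetal and 2‑OH free, with no stereocentre touched.

**Step 8**
Reactants: 15 3,4‑O‑isopropylidene‑β‑L‑arabinopyranose
Product: 16 (3Z,5S)‑5‑hydroxy‑5‑[(4R,5S)‑5‑(hydroxymethyl)‑2,2‑dimethyl‑1,3‑dioxolan‑4‑yl]pent‑3‑enoic acid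
Conditions: [Ph3P(CH2)2CO2H]Br (3 equiv), NaHMDS (7 equiv), THF, −78 °C → rt; 1 M HCl to pH 4
Reagents that add atoms: (2‑carboxyethyl)triphenylphosphonium bromide, OC(=O)CC[P+](c1ccccc1)(c1ccccc1)c1ccccc1.[Br-]
Why: Wittig olefination of the lactol's open‑chain aldehyde by the non‑stabilised carboxylate ylide (excess base covers the free OH groups) adds C1–C3, and sugar C2, C3, C4 become C5, C6, C7 unchanged.

**Step 9**
Reactants: 16 (3Z,5S)‑5‑hydroxy‑5‑[(4R,5S)‑5‑(hydroxymethyl)‑2,2‑dimethyl‑1,3‑dioxolan‑4‑yl]pent‑3‑enoic acid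
Product: 18 (6S)‑6‑[(4R,5S)‑5‑(hydroxymethyl)‑2,2‑dimethyl‑1,3‑dioxolan‑4‑yl]oxan‑2‑one, via saturated hydroxy acid 17 (not isolated)
Conditions: H2 (1 atm), Pt/C, EtOAc, rt; filter; DCC, DMAP (cat.), CH2Cl2 (0.02 M), 0 °C → rt
Reagents that add atoms: none
Why: Heterogeneous hydrogenation (Pt limits allylic C–O hydrogenolysis) followed by Steglich‑type lactonisation closes the six‑membered ring onto the C5 hydroxyl much faster than the remote primary alcohol is acylated, so C8–OH is left as the only free hydroxyl.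

**Step 10**
Reactants: 18 (6S)‑6‑[(4R,5S)‑5‑(hydroxymethyl)‑2,2‑dimethyl‑1,3‑dioxolan‑4‑yl]oxan‑2‑one
Product: 19 (4R,5R)‑2,2‑dimethyl‑5‑[(2S)‑6‑oxooxan‑2‑yl]‑1,3‑dioxolane‑4‑carbaldehyde
Conditions: Dess–Martin periodinane, pyridine, CH2Cl2, 0 °C → rt; used crude
Reagents that add atoms: none
Why: Dess–Martin oxidation under buffered, non‑enolising conditions gives the α‑alkoxy aldehyde without epimerising C7, the centre that later steers the ring closure.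

**Step 11**
Reactants: 13 4‑chloro‑2‑[(2Z,5Z)‑octa‑2,5‑dien‑1‑yl]furan; 19 (4R,5R)‑2,2‑dimethyl‑5‑[(2S)‑6‑oxooxan‑2‑yl]‑1,3‑dioxolane‑4‑carbaldehyde
Product: 22 (6S)‑6‑[(4R,5S)‑5‑{[3‑chloro‑5‑((2Z,5Z)‑octa‑2,5‑dien‑1‑yl)furan‑2‑yl](hydroxy)methyl}‑2,2‑dimethyl‑1,3‑dioxolan‑4‑yl]oxan‑2‑one (C8 epimers), via furyllithium 20 (not isolated), via furyltitanium triisopropoxide 21 (not isolated)
Conditions: LDA, THF, −78 °C; ClTi(OiPr)3, −78 → −40 °C; 19, −78 → −20 °C; H2O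
Reagents that add atoms: none
Why: Directed ortho‑lithiation at the C–H between O and Cl, then transmetalation to a Reetz‑type organotitanium, gives aldehyde‑selective 1,2‑addition that spares the δ‑lactone; the new C8 centre forms as a mixture, which is harmless because C8 is ionised in step 13.

**Step 12**
Reactants: 22 (6S)‑6‑[(4R,5S)‑5‑{[3‑chloro‑5‑((2Z,5Z)‑octa‑2,5‑dien‑1‑yl)furan‑2‑yl](hydroxy)methyl}‑2,2‑dimethyl‑1,3‑dioxolan‑4‑yl]oxan‑2‑one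
Product: 24 methyl (5S)‑5‑acetoxy‑5‑[(4R,5R)‑5‑{acetoxy[3‑chloro‑5‑((2Z,5Z)‑octa‑2,5‑dien‑1‑yl)furan‑2‑yl]methyl}‑2,2‑dimethyl‑1,3‑dioxolan‑4‑yl]pentanoate (C8 epimers), via seco‑ester diol 23 (not isolated)
Conditions: NaOMe (0.2 equiv), MeOH, 0 °C; AcOH quench, evaporate below 25 °C; Ac2O, pyridine, DMAP (cat.), CH2Cl2, 0 °C → rt
Reagents that add atoms: methanol, CO; acetic anhydride, CC(=O)OC(C)=O
Why: Methoxide transesterification (Zemplén type) opens the δ‑lactone to the methyl ester in neat methanol, and immediate acetylation traps the C5 hydroxyl against relactonisation and turns the furyl carbinol into a leaving group.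

**Step 13**
Reactants: 24 methyl (5S)‑5‑acetoxy‑5‑[(4R,5R)‑5‑{acetoxy[3‑chloro‑5‑((2Z,5Z)‑octa‑2,5‑dien‑1‑yl)furan‑2‑yl]methyl}‑2,2‑dimethyl‑1,3‑dioxolan‑4‑yl]pentanoate
Product: 25 methyl (5S,6S,7S)‑5‑acetoxy‑7‑{(1S,2S)‑4‑chloro‑2‑hydroxy‑2‑[(2Z,5Z)‑octa‑2,5‑dien‑1‑yl]‑5‑oxocyclopent‑3‑en‑1‑yl}‑6,7‑dihydroxyheptanoate
Conditions: Dy(OTf)3 (10 mol%), t‑BuOH–H2O (5:1), 80 °C
Reagents that add atoms: water, O
Why: Piancatelli rearrangement: the furfuryl acetate ionises, water adds at the alkyl‑bearing furan carbon, and the ring‑opened 1,4‑dihydroxypentadienyl cation closes by 4π‑conrotatory electrocyclisation with the C12 hydroxyl rotating outward (trans to the C8 chain) and the C8–C12 bond forming anti to the C7–O bond of the A(1,3)‑locked arabinose‑derived C7, which by this model gives the C12 arrangement of the target (12S by CIP here, 12R in 27); this sense is predicted, not proven, and the same aqueous Lewis acid cleaves the acetonide.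

**Step 14**
Reactants: 25 methyl (5S,6S,7S)‑5‑acetoxy‑7‑{(1S,2S)‑4‑chloro‑2‑hydroxy‑2‑[(2Z,5Z)‑octa‑2,5‑dien‑1‑yl]‑5‑oxocyclopent‑3‑en‑1‑yl}‑6,7‑dihydroxyheptanoate
Product: 27 punaglandin 3 = methyl (5S,6S,7E)‑5,6‑diacetoxy‑7‑{(2R)‑4‑chloro‑2‑hydroxy‑2‑[(2Z,5Z)‑octa‑2,5‑dien‑1‑yl]‑5‑oxocyclopent‑3‑en‑1‑ylidene}heptanoate, via 5,6,7‑triacetate 26 (not isolated)
Conditions: Ac2O, pyridine, DMAP (cat.), CH2Cl2, 0 °C → rt; then DBU, 0 °C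
Reagents that add atoms: acetic anhydride, CC(=O)OC(C)=O
Why: Acetylation of the two secondary alcohols (the hindered tertiary C12–OH stays free) followed by E1cB elimination of the β‑acetoxy ketone removes the C7 and C8 centres and gives the thermodynamically preferred 7E enone, leaving C5, C6 and C12 untouched.

**Compound list**
1 | prop‑2‑yn‑1‑ol | C#CCO | starting material
2 | 1‑bromopent‑2‑yne | CCC#CCBr | starting material
3 | octa‑2,5‑diyn‑1‑ol | CCC#CCC#CCO | intermediate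
4 | (2Z,5Z)‑octa‑2,5‑dien‑1‑ol | CC/C=C\C/C=C\CO | intermediate
5 | (2Z,5Z)‑1‑bromoocta‑2,5‑diene | CC/C=C\C/C=C\CBr | intermediate
6 | 3‑bromofuran | Brc1ccoc1 | starting material
7 | furan‑3‑yllithium | [Li]c1ccoc1 | intermediate
8 | 3‑chlorofuran | Clc1ccoc1 | intermediate
9 | (3‑chlorofuran‑2‑yl)lithium | [Li]c1occc1Cl | intermediate
10 | 3‑chloro‑2‑(trimethylsilyl)furan | C[Si](C)(C)c1occc1Cl | intermediate
11 | [4‑chloro‑5‑(trimethylsilyl)furan‑2‑yl]lithium | [Li]c1cc(Cl)c(o1)[Si](C)(C)C | intermediate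
12 | {3‑chloro‑5‑[(2Z,5Z)‑octa‑2,5‑dien‑1‑yl]furan‑2‑yl}trimethylsilane | CC/C=C\C/C=C\Cc1cc(Cl)c(o1)[Si](C)(C)C | intermediate
13 | 4‑chloro‑2‑[(2Z,5Z)‑octa‑2,5‑dien‑1‑yl]furan | CC/C=C\C/C=C\Cc1cc(Cl)co1 | intermediate
14 | L‑arabinose (open‑chain form drawn) | OC[C@H](O)[C@H](O)[C@@H](O)C=O | starting material
15 | 3,4‑O‑isopropylidene‑β‑L‑arabinopyranose | O[C@H]1OC[C@@H]2OC(C)(C)O[C@@H]2[C@H]1O | intermediate
16 | (3Z,5S)‑5‑hydroxy‑5‑[(4R,5S)‑5‑(hydroxymethyl)‑2,2‑dimethyl‑1,3‑dioxolan‑4‑yl]pent‑3‑enoic acid | OC[C@@H]1OC(C)(C)O[C@@H]1[C@@H](O)/C=C\CC(=O)O | intermediate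
17 | (5S)‑5‑hydroxy‑5‑[(4R,5S)‑5‑(hydroxymethyl)‑2,2‑dimethyl‑1,3‑dioxolan‑4‑yl]pentanoic acid | OC[C@@H]1OC(C)(C)O[C@@H]1[C@@H](O)CCCC(=O)O | intermediate
18 | (6S)‑6‑[(4R,5S)‑5‑(hydroxymethyl)‑2,2‑dimethyl‑1,3‑dioxolan‑4‑yl]oxan‑2‑one | OC[C@@H]1OC(C)(C)O[C@@H]1[C@@H]2CCCC(=O)O2 | intermediate
19 | (4R,5R)‑2,2‑dimethyl‑5‑[(2S)‑6‑oxooxan‑2‑yl]‑1,3‑dioxolane‑4‑carbaldehyde | O=C[C@@H]1OC(C)(C)O[C@@H]1[C@@H]2CCCC(=O)O2 | intermediate
20 | {3‑chloro‑5‑[(2Z,5Z)‑octa‑2,5‑dien‑1‑yl]furan‑2‑yl}lithium | [Li]c1oc(C/C=C\C/C=C\CC)cc1Cl | intermediate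
21 | {3‑chloro‑5‑[(2Z,5Z)‑octa‑2,5‑dien‑1‑yl]furan‑2‑yl}tri(propan‑2‑yloxy)titanium | CC(C)O[Ti](OC(C)C)(OC(C)C)c1oc(C/C=C\C/C=C\CC)cc1Cl | intermediate
22 | (6S)‑6‑[(4R,5S)‑5‑{[3‑chloro‑5‑((2Z,5Z)‑octa‑2,5‑dien‑1‑yl)furan‑2‑yl](hydroxy)methyl}‑2,2‑dimethyl‑1,3‑dioxolan‑4‑yl]oxan‑2‑one, C8 epimers | CC/C=C\C/C=C\Cc1cc(Cl)c(o1)C(O)[C@@H]2OC(C)(C)O[C@@H]2[C@@H]3CCCC(=O)O3 | intermediate
23 | methyl (5S)‑5‑hydroxy‑5‑[(4R,5S)‑5‑{[3‑chloro‑5‑((2Z,5Z)‑octa‑2,5‑dien‑1‑yl)furan‑2‑yl](hydroxy)methyl}‑2,2‑dimethyl‑1,3‑dioxolan‑4‑yl]pentanoate, C8 epimers | CC/C=C\C/C=C\Cc1cc(Cl)c(o1)C(O)[C@@H]2OC(C)(C)O[C@@H]2[C@H](CCCC(=O)OC)O | intermediate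
24 | methyl (5S)‑5‑acetoxy‑5‑[(4R,5R)‑5‑{acetoxy[3‑chloro‑5‑((2Z,5Z)‑octa‑2,5‑dien‑1‑yl)furan‑2‑yl]methyl}‑2,2‑dimethyl‑1,3‑dioxolan‑4‑yl]pentanoate, C8 epimers | CC/C=C\C/C=C\Cc1cc(Cl)c(o1)C(OC(C)=O)[C@@H]2OC(C)(C)O[C@@H]2[C@H](CCCC(=O)OC)OC(C)=O | intermediate
25 | methyl (5S,6S,7S)‑5‑acetoxy‑7‑{(1S,2S)‑4‑chloro‑2‑hydroxy‑2‑[(2Z,5Z)‑octa‑2,5‑dien‑1‑yl]‑5‑oxocyclopent‑3‑en‑1‑yl}‑6,7‑dihydroxyheptanoate | CC/C=C\C/C=C\C[C@@]1(O)C=C(Cl)C(=O)[C@H]1[C@H](O)[C@H](O)[C@H](CCCC(=O)OC)OC(C)=O | intermediate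
26 | methyl (5S,6R,7S)‑5,6,7‑triacetoxy‑7‑{(1S,2S)‑4‑chloro‑2‑hydroxy‑2‑[(2Z,5Z)‑octa‑2,5‑dien‑1‑yl]‑5‑oxocyclopent‑3‑en‑1‑yl}heptanoate | CC/C=C\C/C=C\C[C@@]1(O)C=C(Cl)C(=O)[C@H]1[C@H](OC(C)=O)[C@H](OC(C)=O)[C@H](CCCC(=O)OC)OC(C)=O | intermediate
27 | punaglandin 3, methyl (5S,6S,7E)‑5,6‑diacetoxy‑7‑{(2R)‑4‑chloro‑2‑hydroxy‑2‑[(2Z,5Z)‑octa‑2,5‑dien‑1‑yl]‑5‑oxocyclopent‑3‑en‑1‑ylidene}heptanoate | CC/C=C\C/C=C\C[C@@]1(O)C=C(Cl)C(=O)/C1=C/[C@H](OC(C)=O)[C@H](CCCC(=O)OC)OC(C)=O | target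

**Total step count:** 14.
**Longest linear sequence:** 9 steps (1, 2, 3, 5, 6, 11, 12, 13, 14); the arabinose branch is 8 steps (7–14) and the 3‑bromofuran branch 7 steps (4, 5, 6, 11–14).

**Three steps most likely to fail**

Step 13 (Piancatelli rearrangement). The furan is deactivated (3‑chloro, 5‑alkyl, α‑oxygenated carbinol) and the sense of C7 → C12 induction rests on a model. Free hydroxyls next to the C5 acetate could also allow acyl migration and relactonisation. Fallback, setting out from 19 and returning at 27: the controlling centre is inverted instead of the conditions. Aldehyde 19 is epimerised at C7 with catalytic DBU in CH2Cl2 to the thermodynamically preferred trans‑dioxolane aldehyde (4S,5R)‑2,2‑dimethyl‑5‑[(2S)‑6‑oxooxan‑2‑yl]‑1,3‑dioxolane‑4‑carbaldehyde F1. Addition of 21 gives the 7‑epi furyl carbinol F2. Methoxide methanolysis gives the 7‑epi seco‑ester diol F3, which is acetylated to the 7‑epi diacetate F4. Dy(OTf)3 in aqueous t‑BuOH gives the 7‑epi cyclopentenone diol F5. Acetylation gives the 7‑epi triacetate F6, and DBU elimination erases C7 and rejoins the route at 27.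

Step 8 (three‑carbon Wittig on a lactol). The carboxyethyl ylide is fragile (it can fragment to acrylate) and the lactol with a free 2‑OH reacts slowly. Fallback, setting out from 15 and returning at 18: methylenation of 15 with Ph3P=CH2 in THF gives the vinyl carbinol (1S)‑1‑[(4R,5S)‑5‑(hydroxymethyl)‑2,2‑dimethyl‑1,3‑dioxolan‑4‑yl]prop‑2‑en‑1‑ol F7. Cross‑metathesis with methyl but‑3‑enoate (Hoveyda–Grubbs II, benzoquinone, CH2Cl2, 40 °C) gives the E hydroxy enoate F8. Hydrogenation over Pt/C gives the saturated hydroxy ester F9, which lactonises with catalytic DBU in warm toluene to 18.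

Step 11 (deprotonation and coupling). LDA may also deprotonate the doubly activated furfurylic/allylic CH2, and the aldehyde must react in preference to the δ‑lactone. Fallback, setting out from 12 and returning at 22: the nucleophile is made by halogen–metal exchange instead of deprotonation. Silane 12 is ipso‑bromodesilylated with NBS in DMF at −20 °C to 2‑bromo‑3‑chloro‑5‑[(2Z,5Z)‑octa‑2,5‑dien‑1‑yl]furan F10. Exchange with i‑PrMgCl·LiCl in THF at −40 °C gives {3‑chloro‑5‑[(2Z,5Z)‑octa‑2,5‑dien‑1‑yl]furan‑2‑yl}magnesium chloride F11, which adds to 19 at −78 °C to give 22.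

**Further compounds**
F1 | step 13 | (4S,5R)‑2,2‑dimethyl‑5‑[(2S)‑6‑oxooxan‑2‑yl]‑1,3‑dioxolane‑4‑carbaldehyde (7‑epi‑19) | O=C[C@H]1OC(C)(C)O[C@@H]1[C@@H]2CCCC(=O)O2
F2 | step 13 | (6S)‑6‑[(4R,5R)‑5‑{[3‑chloro‑5‑((2Z,5Z)‑octa‑2,5‑dien‑1‑yl)furan‑2‑yl](hydroxy)methyl}‑2,2‑dimethyl‑1,3‑dioxolan‑4‑yl]oxan‑2‑one (7‑epi‑22) | CC/C=C\C/C=C\Cc1cc(Cl)c(o1)C(O)[C@H]2OC(C)(C)O[C@@H]2[C@@H]3CCCC(=O)O3
F3 | step 13 | methyl (5S)‑5‑hydroxy‑5‑[(4R,5R)‑5‑{[3‑chloro‑5‑((2Z,5Z)‑octa‑2,5‑dien‑1‑yl)furan‑2‑yl](hydroxy)methyl}‑2,2‑dimethyl‑1,3‑dioxolan‑4‑yl]pentanoate (7‑epi‑23) | CC/C=C\C/C=C\Cc1cc(Cl)c(o1)C(O)[C@H]2OC(C)(C)O[C@@H]2[C@H](CCCC(=O)OC)O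
F4 | step 13 | methyl (5S)‑5‑acetoxy‑5‑[(4R,5S)‑5‑{acetoxy[3‑chloro‑5‑((2Z,5Z)‑octa‑2,5‑dien‑1‑yl)furan‑2‑yl]methyl}‑2,2‑dimethyl‑1,3‑dioxolan‑4‑yl]pentanoate (7‑epi‑24) | CC/C=C\C/C=C\Cc1cc(Cl)c(o1)C(OC(C)=O)[C@H]2OC(C)(C)O[C@@H]2[C@H](CCCC(=O)OC)OC(C)=O
F5 | step 13 | methyl (5S,6S,7R)‑5‑acetoxy‑7‑{(1S,2S)‑4‑chloro‑2‑hydroxy‑2‑[(2Z,5Z)‑octa‑2,5‑dien‑1‑yl]‑5‑oxocyclopent‑3‑en‑1‑yl}‑6,7‑dihydroxyheptanoate (7‑epi‑25) | CC/C=C\C/C=C\C[C@@]1(O)C=C(Cl)C(=O)[C@H]1[C@@H](O)[C@H](O)[C@H](CCCC(=O)OC)OC(C)=O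
F6 | step 13 | methyl (5S,6R,7R)‑5,6,7‑triacetoxy‑7‑{(1S,2S)‑4‑chloro‑2‑hydroxy‑2‑[(2Z,5Z)‑octa‑2,5‑dien‑1‑yl]‑5‑oxocyclopent‑3‑en‑1‑yl}heptanoate (7‑epi‑26) | CC/C=C\C/C=C\C[C@@]1(O)C=C(Cl)C(=O)[C@H]1[C@@H](OC(C)=O)[C@H](OC(C)=O)[C@H](CCCC(=O)OC)OC(C)=O
F7 | step 8 | (1S)‑1‑[(4R,5S)‑5‑(hydroxymethyl)‑2,2‑dimethyl‑1,3‑dioxolan‑4‑yl]prop‑2‑en‑1‑ol | OC[C@@H]1OC(C)(C)O[C@@H]1[C@@H](O)C=C
F8 | step 8 | methyl (3E,5S)‑5‑hydroxy‑5‑[(4R,5S)‑5‑(hydroxymethyl)‑2,2‑dimethyl‑1,3‑dioxolan‑4‑yl]pent‑3‑enoate | OC[C@@H]1OC(C)(C)O[C@@H]1[C@@H](O)/C=C/CC(=O)OC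
F9 | step 8 | methyl (5S)‑5‑hydroxy‑5‑[(4R,5S)‑5‑(hydroxymethyl)‑2,2‑dimethyl‑1,3‑dioxolan‑4‑yl]pentanoate | OC[C@@H]1OC(C)(C)O[C@@H]1[C@@H](O)CCCC(=O)OC
F10 | step 11 | 2‑bromo‑3‑chloro‑5‑[(2Z,5Z)‑octa‑2,5‑dien‑1‑yl]furan | CC/C=C\C/C=C\Cc1cc(Cl)c(Br)o1
F11 | step 11 | {3‑chloro‑5‑[(2Z,5Z)‑octa‑2,5‑dien‑1‑yl]furan‑2‑yl}magnesium chloride | CC/C=C\C/C=C\Cc1cc(Cl)c(o1)[Mg]Cl
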